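## Retrosynthetic overview

1. Target numbering: C1 = oxirane carbon bearing CH2OBz, C2 = CHOH, C3 = CHOBz, C4=C5, C6 = oxirane CH. Enabling feature: the C2 hydroxyl oxygen is 1,4-related to C5, and C2(OH)–C3(OBz)–C4=C5 is what anti SN2' attack of benzoate at C3 leaves of a 2,5-dihydrofuran ring C2–C3=C4–C5–O. C2 to C5 plus that oxygen are therefore a furan, and C1–C6 a two-carbon dienophile.
2. Oxirane (C1–C6) last, by epoxidation of dienol 10 directed by the C2 hydroxyl.
3. C3–OBz and C4=C5 from rhodium-catalysed opening of the C5–O bond of the oxygen-bridged bicycle 9. The bridge is a ring the target does not contain, built to carry the chirality and cleaved here.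
4. C1–C2 and C5–C6 together, by a catalytic enantioselective Diels–Alder reaction of furan with 2-bromoacrolein. Bromohydrin, spiro-oxirane and allylic alcohol then turn the adduct into 8, the formal propargyl alcohol adduct.
5. Ring order: carbocycle plus temporary oxygen bridge (step 2), bridge opened (step 6), oxirane (step 7).

Key step: step 2

## Assumptions

- Step 2: the (S)-tryptophan-derived oxazaborolidinone is taken to open the same face of 2-bromoacrolein to furan as to cyclopentadiene, which gives the (2R) adduct 5 as drawn. Were the sense opposite, the catalyst from N-tosyl-D-tryptophan would be used with no other change.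
- Step 6: the ligand antipode named is taken to be the matched one for cleavage of the C4–O bond of 9. Its mirror image is the alternative if a first run shows the other regioisomer.
- 2-Bromoacrolein does not store well, so it is made in step 1 and used fresh. Enantiomeric purity is to be raised, if needed, by crystallisation of 10 or 11.

## Route

Step 1
Reactants: 1 acrolein
Product: 3 2-bromoprop-2-enal, via 2,3-dibromopropanal 2 (not isolated)
Conditions: Br2 (1.0 equiv), CH2Cl2, −78 °C; then Et3N (1.05 equiv), −78 → 0 °C; distilled under reduced pressure, used at once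
Reagents that add atoms: bromine, BrBr
Why: Addition of bromine to the enal and triethylamine-induced E1cB loss of HBr from the acidic α-position (bromination–dehydrobromination) is the standard entry to 2-haloacroleins, and no stereocentre survives.

Step 2
Reactants: 3 2-bromoprop-2-enal; 4 furan
Product: 6 [(1R,2S,4R)-2-bromo-7-oxabicyclo[2.2.1]hept-5-en-2-yl]methanol, via exo-formyl bromoaldehyde cycloadduct 5 (not isolated)
Conditions: (4S)-2-butyl-4-(1H-indol-3-ylmethyl)-3-tosyl-1,3,2-oxazaborolidin-5-one (10 mol%, made in the flask from N-tosyl-L-tryptophan and n-BuB(OH)2), furan (5 equiv), CH2Cl2, −78 °C; then NaBH4, EtOH, −78 → −20 °C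
Reagents that add atoms: none
Why: This is a Lewis-acid-catalysed, concerted but asynchronous [4+2] cycloaddition (Diels–Alder reaction) of furan with boron-bound 2-bromoacrolein, and the closest known reaction type is the oxazaborolidinone-catalysed enantioselective Diels–Alder addition of 2-haloacroleins to furan and cyclopentadiene. It closes one ring, the six-membered carbocycle (C1–C6 of the bicycle, the future cyclohexene), by intermolecular suprafacial–suprafacial [4+2] closure that forms C1–C2 and C3–C4 and makes the furan oxygen the one-atom bridge O7. The quaternary C2 is set by the catalyst, whose indole ring covers one face of the bound enal so that furan adds to the open face, and the bridgeheads C1 and C4 follow from C2 through the exo-formyl (bromine endo) transition state that 2-substituted acroleins prefer; furan is symmetric, so there is no regiochemical question. The step needs enantioface selectivity (catalyst), exo selectivity (the 2-bromo substituent) and kinetic control against cycloreversion and conjugate (Friedel–Crafts) alkylation of furan, which −78 °C and the NaBH4 reduction of 5 in the same flask should secure. Any endo-formyl isomer must be removed at 6, because after step 4 it would give the enantiomer of 8. Bridgehead C1 becomes the carbinol carbon C2 of the target and O7 its hydroxyl oxygen, so this step fixes the absolute configuration from which the other three stereocentres are later relayed.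

Step 3
Reactants: 6 [(1R,2S,4R)-2-bromo-7-oxabicyclo[2.2.1]hept-5-en-2-yl]methanol
Product: 7 (1R,2R,4R)-spiro[7-oxabicyclo[2.2.1]hept-5-ene-2,2'-oxirane]
Conditions: K2CO3 (1.5 equiv), MeOH, 0 °C → rt
Reagents that add atoms: none
Why: Intramolecular Williamson etherification (3-exo-tet oxirane closure of a bromohydrin), in which the primary alkoxide displaces the endo tertiary bromide from the exo face with inversion at C2, puts the oxirane oxygen exo (a configuration erased again in step 4) and leaves the bridgeheads untouched.

Step 4
Reactants: 7 (1R,2R,4R)-spiro[7-oxabicyclo[2.2.1]hept-5-ene-2,2'-oxirane]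
Product: 8 [(1R,4S)-7-oxabicyclo[2.2.1]hepta-2,5-dien-2-yl]methanol
Conditions: Et2Al(TMP) (3 equiv, from Et2AlCl and lithium 2,2,6,6-tetramethylpiperidide), toluene, 0 °C
Reagents that add atoms: none
Why: Aluminium amide-promoted isomerisation of a 1,1-disubstituted epoxide to an allylic alcohol (syn β-elimination through a cyclic transition state on the aluminium-bound oxirane) should work because the exo oxirane oxygen is eclipsed with the exo C3–H, the only β-hydrogen whose loss does not give a bridgehead alkene, so the C2=C3 bond forms in the ring, the oxygen ends on the exocyclic CH2, no new stereocentre arises and C1 and C4 keep their configuration.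

Step 5
Reactants: 8 [(1R,4S)-7-oxabicyclo[2.2.1]hepta-2,5-dien-2-yl]methanol
Product: 9 [(1R,4S)-7-oxabicyclo[2.2.1]hepta-2,5-dien-2-yl]methyl benzoate
Conditions: BzCl (1.2 equiv), Et3N, DMAP (cat.), CH2Cl2, 0 °C
Reagents that add atoms: benzoyl chloride, O=C(Cl)c1ccccc1
Why: DMAP-catalysed acylation of a primary allylic alcohol under basic conditions suits the acid-sensitive oxanorbornadiene and touches no stereocentre.

Step 6
Reactants: 9 [(1R,4S)-7-oxabicyclo[2.2.1]hepta-2,5-dien-2-yl]methyl benzoate
Product: 10 [(5S,6S)-5-(benzoyloxy)-6-hydroxycyclohexa-1,3-dien-1-yl]methyl benzoate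
Conditions: [Rh(cod)Cl]2 (2.5 mol%), (S)-1-[(R)-2-(diphenylphosphino)ferrocenyl]ethyldi-tert-butylphosphine (6 mol%), PhCO2H (3 equiv), Et3N (3 equiv), THF, 25 → 50 °C
Reagents that add atoms: benzoic acid, O=C(O)c1ccccc1
Why: In this rhodium-catalysed ring opening of an oxabicyclic alkene by a carboxylate (formal anti SN2' substitution), monovalent rhodium binds the exo face and inserts with retention into the doubly allylic bridgehead C4–O bond and benzoate then attacks the dienyl terminus C6 from the endo face opposite rhodium, so the new C5 stereocentre of 10 carries its benzoate trans to the C6 hydroxyl (whose configuration is that of bridgehead C1 of 9), while cleavage of C4–O rather than C1–O is secured by the matched ligand antipode and by the substrate, since only this cleavage puts the CH2OBz-bearing carbon at a terminus of the dienyl unit and leaves the unhindered CH terminus next to the alkoxide for attack.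

Step 7
Reactants: 10 [(5S,6S)-5-(benzoyloxy)-6-hydroxycyclohexa-1,3-dien-1-yl]methyl benzoate
Product: 11 (−)-pipoxide, [(1R,2R,3S,6S)-3-(benzoyloxy)-2-hydroxy-7-oxabicyclo[4.1.0]hept-4-en-1-yl]methyl benzoate
Conditions: VO(acac)2 (5 mol%), t-BuOOH (1.3 equiv, in decane), CH2Cl2, 0 °C
Reagents that add atoms: tert-butyl hydroperoxide, CC(C)(C)OO
Why: In this hydroxyl-directed epoxidation of an allylic alcohol by a vanadium alkylperoxide, the C6 hydroxyl of 10 binds pentavalent vanadium and delivers oxygen to the adjacent trisubstituted C1=C2 bond on its own face, which sets both oxirane carbons cis to the hydroxyl as in the target, while the C3=C4 bond, flanked by the deactivating allylic benzoate and only homoallylic to the hydroxyl, should be left.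

## Compound list

1 | acrolein (prop-2-enal) | C=CC=O | starting material
2 | 2,3-dibromopropanal (racemic) | O=CC(Br)CBr | intermediate
3 | 2-bromoprop-2-enal (2-bromoacrolein) | C=C(Br)C=O | intermediate
4 | furan | c1ccoc1 | starting material
5 | (1R,2R,4R)-2-bromo-7-oxabicyclo[2.2.1]hept-5-ene-2-carbaldehyde (formyl exo, bromine endo) | O=C[C@@]1(Br)C[C@@H]2C=C[C@H]1O2 | intermediate
6 | [(1R,2S,4R)-2-bromo-7-oxabicyclo[2.2.1]hept-5-en-2-yl]methanol (CH2OH exo, bromine endo) | OC[C@@]1(Br)C[C@@H]2C=C[C@H]1O2 | intermediate
7 | (1R,2R,4R)-spiro[7-oxabicyclo[2.2.1]hept-5-ene-2,2'-oxirane] (oxirane oxygen exo) | C1O[C@]12C[C@@H]3C=C[C@H]2O3 | intermediate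
8 | [(1R,4S)-7-oxabicyclo[2.2.1]hepta-2,5-dien-2-yl]methanol | OCC1=C[C@@H]2C=C[C@H]1O2 | intermediate
9 | [(1R,4S)-7-oxabicyclo[2.2.1]hepta-2,5-dien-2-yl]methyl benzoate | O=C(OCC1=C[C@@H]2C=C[C@H]1O2)c1ccccc1 | intermediate
10 | [(5S,6S)-5-(benzoyloxy)-6-hydroxycyclohexa-1,3-dien-1-yl]methyl benzoate (5-OBz and 6-OH trans) | O=C(OCC1=CC=C[C@H](OC(=O)c2ccccc2)[C@H]1O)c1ccccc1 | intermediate
11 | (−)-pipoxide, [(1R,2R,3S,6S)-3-(benzoyloxy)-2-hydroxy-7-oxabicyclo[4.1.0]hept-4-en-1-yl]methyl benzoate | O=C(OC[C@]12O[C@H]1C=C[C@H](OC(=O)c1ccccc1)[C@H]2O)c1ccccc1 | target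

## Count and risks

Total step count: 7. Longest linear sequence: 7 steps (1 → 3 → 6 → 7 → 8 → 9 → 10 → 11).

Steps most likely to fail:

1. Step 6. What may go wrong: rhodium- or acid-induced isomerisation of the oxanorbornadiene to a phenol; aromatisation of the dihydroarene product by loss of benzoic acid or water; insertion into the other bridgehead C–O bond; base-induced benzoyl migration between the vicinal oxygens. Fallback, setting out from 8 and coming back at 11: the oxirane is made before the bridge is opened, so neither substrate nor product can aromatise. 8 is epoxidised (VO(acac)2, t-BuOOH, CH2Cl2, 0 °C; the primary allylic hydroxyl delivers oxygen to the C2=C3 bond on the exo face, the face of the oxygen bridge) to [(1R,2R,4S,5S)-3,8-dioxatricyclo[3.2.1.0(2,4)]oct-6-en-2-yl]methanol F1. This is benzoylated (BzCl, Et3N, DMAP, CH2Cl2) to [(1R,2R,4S,5S)-3,8-dioxatricyclo[3.2.1.0(2,4)]oct-6-en-2-yl]methyl benzoate F2. The rhodium/benzoate opening is then run on F2 (same [Rh(cod)Cl]2/ligand system with tetrabutylammonium iodide as additive, PhCO2H/Et3N, THF, 60–80 °C, since the bridgehead C–O bonds are now only singly allylic) and gives 11 directly: the exo oxirane already stands cis to the bridge oxygen and benzoate enters trans to it.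

2. Step 4. What may go wrong: deprotonation at the oxirane CH2 with carbenoid rearrangement, or Lewis-acid-induced rearrangement of the spiro-oxirane to an aldehyde, instead of β-elimination; decomposition of the strained diene alcohol on work-up. Fallback, setting out from 5 and coming back at 8: 5 is worked up cold instead of being reduced and is dehydrobrominated with DBU (CH2Cl2, 0 °C; syn E2 of the endo bromide with the endo C3–H, the only elimination that does not give a bridgehead alkene) to (1R,4S)-7-oxabicyclo[2.2.1]hepta-2,5-diene-2-carbaldehyde F3. Luche reduction of F3 (NaBH4, CeCl3·7H2O, MeOH, −40 °C) gives 8 by 1,2-reduction.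

3. Step 2. What may go wrong: insufficient enantioface or exo selectivity with furan; erosion of selectivity by cycloreversion; conjugate alkylation of furan instead of cycloaddition. Fallback, setting out from 3 and 4 and coming back at 7: control by resolution instead of by the catalyst. The cycloaddition is run with the oxazaborolidinone made from racemic N-tosyltryptophan and quenched with NaBH4 as before, which gives the racemic bromohydrin rac-[(1R,2S,4R)-2-bromo-7-oxabicyclo[2.2.1]hept-5-en-2-yl]methanol F4. Acylation with (1S)-(−)-camphanic chloride (pyridine, CH2Cl2) gives two diastereomeric esters, which are separated by crystallisation or chromatography: [(1R,2S,4R)-2-bromo-7-oxabicyclo[2.2.1]hept-5-en-2-yl]methyl (1S,4R)-camphanate F5 and [(1S,2R,4S)-2-bromo-7-oxabicyclo[2.2.1]hept-5-en-2-yl]methyl (1S,4R)-camphanate F6. F5 with K2CO3 in MeOH loses the auxiliary as its methyl ester and closes in the same flask to 7.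

Further compounds
F1 | step 6 | [(1R,2R,4S,5S)-3,8-dioxatricyclo[3.2.1.0(2,4)]oct-6-en-2-yl]methanol | OC[C@]12O[C@H]1[C@@H]3C=C[C@H]2O3
F2 | step 6 | [(1R,2R,4S,5S)-3,8-dioxatricyclo[3.2.1.0(2,4)]oct-6-en-2-yl]methyl benzoate | O=C(OC[C@]12O[C@H]1[C@@H]3C=C[C@H]2O3)c1ccccc1
F3 | step 4 | (1R,4S)-7-oxabicyclo[2.2.1]hepta-2,5-diene-2-carbaldehyde | O=CC1=C[C@@H]2C=C[C@H]1O2
F4 | step 2 | rac-[(1R,2S,4R)-2-bromo-7-oxabicyclo[2.2.1]hept-5-en-2-yl]methanol (both enantiomers) | OC[C@@]1(Br)C[C@@H]2C=C[C@H]1O2.OC[C@]1(Br)C[C@H]2C=C[C@@H]1O2
F5 | step 2 | [(1R,2S,4R)-2-bromo-7-oxabicyclo[2.2.1]hept-5-en-2-yl]methyl (1S,4R)-4,7,7-trimethyl-3-oxo-2-oxabicyclo[2.2.1]heptane-1-carboxylate | O=C(OC[C@@]1(Br)C[C@@H]2C=C[C@H]1O2)[C@@]12CC[C@@](C)(C(=O)O1)C2(C)C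
F6 | step 2 | [(1S,2R,4S)-2-bromo-7-oxabicyclo[2.2.1]hept-5-en-2-yl]methyl (1S,4R)-4,7,7-trimethyl-3-oxo-2-oxabicyclo[2.2.1]heptane-1-carboxylate | O=C(OC[C@]1(Br)C[C@H]2C=C[C@@H]1O2)[C@@]12CC[C@@](C)(C(=O)O1)C2(C)C
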